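**Assumption:** the target is planar and achiral (no stereocentre), so "single enantiomer" adds no stereochemical requirement. The only sp3 centre on the way (C3 of intermediate 6) is transient, racemic, and lost on tautomerisation.

## Retrosynthetic overview

1. Target 7 ⇒ nitroarene 3 by disconnecting N1–C2: a deoxygenative (nitrene-type) ring closure onto a gem-dibromoalkene, in which a 1,2-bromine shift leaves one Br on C2 and one on C3.
2. Nitroarene 3 ⇒ aldehyde 1 + CBr4 (2) by disconnecting the C=C bond (Ramirez dibromo-olefination).
3. Ring order: the benzene ring is bought with the C7–Br and the nitrogen already in place; the pyrrole ring is formed last, in the final step.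

## Route

**Step 1**
Reactants: 1 3-bromo-2-nitrobenzaldehyde; 2 carbon tetrabromide
Product: 3 1-bromo-3-(2,2-dibromoethenyl)-2-nitrobenzene
Conditions: CBr4 (1.5 equiv), PPh3 (3.0 equiv), CH2Cl2, 0 °C → rt
Reagents that add atoms: carbon tetrabromide, BrC(Br)(Br)Br
Why: Ramirez gem-dibromo-olefination (first stage of the Corey–Fuchs sequence): Ph3P=CBr2 made in situ from PPh3/CBr4 does a Wittig reaction on the electron-poor aldehyde, the nitro group and aryl bromide are inert to PPh3 at this temperature, and no stereocentre is formed.

**Step 2**
Reactants: 3 1-bromo-3-(2,2-dibromoethenyl)-2-nitrobenzene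
Product: 7 2,3,7-tribromo-1H-indole, via nitrosoarene 4 (not isolated), via 2,2,7-tribromo-2H-indole 5 (not isolated), via 2,3,7-tribromo-3H-indole 6 (not isolated)
Conditions: MoO2Cl2(dmf)2 (5 mol%), PPh3 (2.2 equiv), degassed PhMe, 110 °C, dark; chromatography on Et3N-deactivated silica
Reagents that add atoms: none
Why: Proposed new method: Mo(VI)/Mo(IV) oxo transfer to PPh3 deoxygenates the nitro group to nitroso compound 4, and the second deoxygenation is coupled to closure of the nitrogen onto the β-carbon of the gem-dibromoalkene (N1–C2 bond, 5-atom electrocyclisation of the nitrene equivalent) to give o-quinoid 2H-indole 5; C2 of 5 has no hydrogen, so re-aromatisation of the benzene ring can only occur by a 1,2-shift (a [1,5]-sigmatropic walk), for which bromine is a good migrating group through a bridged bromonium-like transition state, giving 3H-indole 6, which tautomerises to 7; the closest known reaction type is the Cadogan–Sundberg reductive cyclisation of β,β-dialkyl- or β,β-diaryl-2-nitrostyrenes with 1,2-carbon shift (and the analogous metal-nitrene cyclisation of β,β-disubstituted styryl azides), whereas a gem-dihaloalkene with halogen as the migrating group has not been shown; no stereocentre remains in the product.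

## Compound list

1 | 3-bromo-2-nitrobenzaldehyde | O=Cc1cccc(Br)c1[N+](=O)[O-] | starting material
2 | carbon tetrabromide | BrC(Br)(Br)Br | starting material
3 | 1-bromo-3-(2,2-dibromoethenyl)-2-nitrobenzene | O=[N+]([O-])c1c(Br)cccc1C=C(Br)Br | intermediate
4 | 1-bromo-3-(2,2-dibromoethenyl)-2-nitrosobenzene | O=Nc1c(Br)cccc1C=C(Br)Br | intermediate
5 | 2,2,7-tribromo-2H-indole | BrC1(Br)C=C2C=CC=C(Br)C2=N1 | intermediate
6 | 2,3,7-tribromo-3H-indole (racemic, transient) | BrC1=Nc2c(Br)cccc2C1Br | intermediate
7 | 2,3,7-tribromo-1H-indole | Brc1[nH]c2c(Br)cccc2c1Br | target

**Total step count:** 2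
**Longest linear sequence:** 2 steps (1 → 3 → 7)

## Steps most likely to fail

The route has only two steps, so both are ranked; there is no third step.

**Step 2 (proposed new step, highest risk).** The risks are:
- halophilic removal of bromine from 5, 6 or 7 by PPh3, which would give 2,7-dibromoindole;
- slow deoxygenation of the twisted 2,6-disubstituted nitroarene;
- heat and light sensitivity of the N–H 2,3-dibromoindole.

The fallback uses known chemistry and sets out from 3. The nitro group is reduced chemoselectively with Fe powder in AcOH/EtOH at 80 °C to give 2-bromo-6-(2,2-dibromoethenyl)aniline F1. The N1–C2 bond is then closed by Pd-catalysed intramolecular vinylic amination (Pd(Pt-Bu3)2 cat., K2CO3, PhMe, 100 °C), where reversible oxidative addition with the bulky phosphine preserves the C2–Br and C7–Br bonds, giving 2,7-dibromo-1H-indole F2. Electrophilic bromination at C3 with NBS (1.0 equiv, DMF, 0 °C) then returns to the route at 7. The same NBS treatment would also convert any 2,7-dibromoindole formed as a side product in step 2 into 7.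

**Step 1.** The risks are a sluggish Wittig reaction on the hindered ortho-nitro aldehyde and difficult separation from Ph3PO. The fallback sets out from 1. Condensation with hydrazine hydrate (EtOH, rt) gives (E)-(3-bromo-2-nitrobenzylidene)hydrazine F3. Copper-catalysed olefination of this hydrazone with CBr4 (CuCl 10 mol%, aq. NH3, DMSO, rt), with loss of N2, comes back to the route at 3 without any phosphorus reagent.

## Further compounds

F1 | step 2 | 2-bromo-6-(2,2-dibromoethenyl)aniline | Nc1c(Br)cccc1C=C(Br)Br
F2 | step 2 | 2,7-dibromo-1H-indole | Brc1cc2cccc(Br)c2[nH]1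
F3 | step 1 | (E)-(3-bromo-2-nitrobenzylidene)hydrazine | N/N=C/c1cccc(Br)c1[N+](=O)[O-]
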